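**Plan**
- Retrosynthesis: cut the prenyl C=C (Wittig) first, then the ring bond between the quaternary carbon and the enolised carbonyl carbon that neighbours the hexanoyl-bearing carbon, then the open 2-acyl-3-oxo ester chain (C-acylation, malonate homologation, benzylation).
- Forward: a MOM-protected benzylic bromide (arene ring) and (3-methylfuran-2-yl)acetic acid are joined by auxiliary alkylation; the chain is extended to a tert-butyl 2-hexanoyl-3-oxo ester; thermolysis closes the carbocycle; acid frees the phenols and opens the former furan ring; Wittig completes the prenyl group.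
- Enabling feature: the 3-methylfuran ring. Its C2=C3 bond is a geometry-locked latent enol ether of the ring carbonyl next to the quaternary carbon, its methyl-bearing C3 becomes the quaternary carbon, and its C4–C5 unit is a latent CH2CHO arm (prenyl precursor).
- Stereochemistry: one Evans alkylation sets an (R)-centre α to the furan; in the ring closure this centre is relayed to the quaternary carbon (allylic 1,3-strain) and is itself erased.

Key step: step 12

Assumption: the enolised triketone ring, the 2-acyl-3-oxo ester 21 and lactol 24 are each drawn as one tautomer; the enolised C2 of 21 and the lactol carbon of 24 carry no defined configuration.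

Step 1
Reactants: 1 2,4-dihydroxy-6-methoxybenzaldehyde
Product: 2 2-methoxy-4,6-bis(methoxymethoxy)benzaldehyde
Conditions: NaH (2.5 equiv), MOMCl (2.5 equiv), DMF, 0 °C to rt
Reagents that add atoms: chloromethyl methyl ether, COCCl
Why: Williamson ether synthesis on both phenoxides should give the bis-MOM ether, NaH being chosen because the hydrogen-bonded 2-OH resists amine bases.

Step 2
Reactants: 2 2-methoxy-4,6-bis(methoxymethoxy)benzaldehyde
Product: 3 [2-methoxy-4,6-bis(methoxymethoxy)phenyl]methanol
Conditions: NaBH4, MeOH, 0 °C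
Reagents that add atoms: none
Why: Borohydride reduction of an aromatic aldehyde is reliable and leaves the MOM acetals untouched.

Step 3
Reactants: 3 [2-methoxy-4,6-bis(methoxymethoxy)phenyl]methanol
Product: 5 1-[3-(hydroxymethyl)-4-methoxy-2,6-bis(methoxymethoxy)phenyl]hexan-1-one, via dilithiated aryl alkoxide 4 (not isolated)
Conditions: n-BuLi (2.2 equiv), THF, 0 °C; then n-C5H11CON(OMe)Me, −78 to 0 °C; H2O
Reagents that add atoms: N-methoxy-N-methylhexanamide, CCCCCC(=O)N(C)OC
Why: After O-lithiation, directed ortho-metalation should occur at the only ring CH flanked by two OMOM groups, and the aryllithium is acylated once by the Weinreb amide (Weinreb ketone synthesis), which puts the hexanoyl group between the two protected phenols.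

Step 4
Reactants: 5 1-[3-(hydroxymethyl)-4-methoxy-2,6-bis(methoxymethoxy)phenyl]hexan-1-one
Product: 6 1-[3-(bromomethyl)-4-methoxy-2,6-bis(methoxymethoxy)phenyl]hexan-1-one
Conditions: CBr4, PPh3, CH2Cl2, 0 °C; used at once
Reagents that add atoms: carbon tetrabromide, BrC(Br)(Br)Br
Why: The Appel reaction converts the primary benzylic alcohol to the bromide under neutral conditions that spare the MOM ethers.

Step 5
Reactants: 7 3-methylfuran-2-carboxylic acid
Product: 9 2-diazo-1-(3-methylfuran-2-yl)ethan-1-one, via 3-methylfuran-2-carbonyl chloride 8 (not isolated)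
Conditions: (COCl)2, cat. DMF, CH2Cl2, 0 °C to rt; evaporate; CH2N2 (2.5 equiv), Et2O, 0 °C
Reagents that add atoms: diazomethane, C=[N+]=[N-]
Why: Acid chloride formation and acylation of diazomethane form the first half of the Arndt–Eistert homologation, the excess diazomethane taking up the HCl.

Step 6
Reactants: 9 2-diazo-1-(3-methylfuran-2-yl)ethan-1-one
Product: 11 2-(3-methylfuran-2-yl)acetic acid, via (3-methylfuran-2-yl)ketene 10 (not isolated)
Conditions: PhCO2Ag (0.1 equiv), Et3N, THF/H2O 10:1, rt, dark
Reagents that add atoms: water, O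
Why: Silver-catalysed Wolff rearrangement gives the furylketene, which is hydrated in situ to the one-carbon-homologated acid.

Step 7
Reactants: 11 2-(3-methylfuran-2-yl)acetic acid; 12 (R)-4-benzyl-1,3-oxazolidin-2-one
Product: 14 (R)-4-benzyl-3-[2-(3-methylfuran-2-yl)acetyl]-1,3-oxazolidin-2-one, via mixed pivalic anhydride 13 (not isolated)
Conditions: t-BuCOCl, Et3N, THF, −20 °C; then 12, LiCl, rt
Reagents that add atoms: none
Why: N-acylation of the oxazolidinone by the mixed pivalic anhydride under LiCl/Et3N activation is the standard way to load an arylacetic acid onto the auxiliary.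

Step 8
Reactants: 14 (R)-4-benzyl-3-[2-(3-methylfuran-2-yl)acetyl]-1,3-oxazolidin-2-one; 6 1-[3-(bromomethyl)-4-methoxy-2,6-bis(methoxymethoxy)phenyl]hexan-1-one
Product: 16 (R)-4-benzyl-3-[(2R)-3-[3-hexanoyl-6-methoxy-2,4-bis(methoxymethoxy)phenyl]-2-(3-methylfuran-2-yl)propanoyl]-1,3-oxazolidin-2-one, via sodium (Z)-enolate 15 (not isolated)
Conditions: NaHMDS (1.1 equiv), THF, −78 °C; then 6, −78 to −40 °C
Reagents that add atoms: none
Why: Evans alkylation, in which the chelated (Z)-enolate is attacked by the benzylic bromide on the face away from the auxiliary benzyl group, should set the (R)-centre α to the furan with high diastereoselectivity.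

Step 9
Reactants: 16 the alkylated imide
Product: 18 (2R)-3-[3-hexanoyl-6-methoxy-2,4-bis(methoxymethoxy)phenyl]-2-(3-methylfuran-2-yl)propanoic acid, via peroxy acid 17 (not isolated)
Conditions: LiOH, 30% H2O2, THF/H2O 3:1, 0 °C; aq. Na2SO3; 1 M HCl to pH 3
Reagents that add atoms: hydrogen peroxide, OO
Why: Hydroperoxide attacks the exocyclic imide carbonyl selectively (standard auxiliary removal) and sulfite reduces the peroxy acid, conditions under which α-aryl-type centres are normally retained.

Step 10
Reactants: 18 the (2R)-acid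
Product: 20 tert-butyl (4R)-5-[3-hexanoyl-6-methoxy-2,4-bis(methoxymethoxy)phenyl]-4-(3-methylfuran-2-yl)-3-oxopentanoate, via acyl imidazolide 19 (not isolated)
Conditions: CDI, THF, rt; then Mg(O2CCH2CO2t-Bu)2, THF, rt; cold dil. HCl work-up
Reagents that add atoms: magnesium bis(3-tert-butoxy-3-oxopropanoate), CC(C)(C)OC(=O)CC(=O)[O-].CC(C)(C)OC(=O)CC(=O)[O-].[Mg+2]
Why: In the Masamune–Brooks homologation the acyl imidazolide is C-acylated by the neutral magnesium malonate half-ester and decarboxylation gives the β-keto ester without strong base, which protects the α-furyl centre.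

Step 11
Reactants: 20 the β-keto ester
Product: 21 tert-butyl (4R)-2-hexanoyl-5-[3-hexanoyl-6-methoxy-2,4-bis(methoxymethoxy)phenyl]-4-(3-methylfuran-2-yl)-3-oxopentanoate (enolised at C2)
Conditions: MgCl2, pyridine, CH2Cl2, 0 °C; n-C5H11COCl, 0 °C to rt
Reagents that add atoms: hexanoyl chloride, CCCCCC(Cl)=O
Why: MgCl2/pyridine-mediated C-acylation of the chelated magnesium enolate of a β-keto ester with an acid chloride should give the 2-acyl-3-oxo ester, deprotonation occurring only at the doubly activated C2 and not at C4.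

Step 12
Reactants: 21 the tert-butyl 2-hexanoyl-3-oxo ester
Product: 23 (3aS)-5-hexanoyl-7-{[3-hexanoyl-6-methoxy-2,4-bis(methoxymethoxy)phenyl]methyl}-6-hydroxy-3a-methyl-1-benzofuran-4(3aH)-one, via diacylketene 22 (not isolated)
Conditions: PhMe, 110 °C, 0.005 M (slow addition), N2
Reagents that add atoms: none
Why: Proposed new method: heating the chelated enol of 21 should extrude t-BuOH to give diacylketene 22, whose sp carbon is attacked in the ketene plane by the enol-ether-like C2=C3 π bond of the furan at the methyl-bearing C3 (ipso), the charge being taken up as an O-stabilised oxocarbenium ion at furan C2 and a 1,3-dioxo enolate, after which loss of the now doubly activated C4–H gives the neutral cross-conjugated trienone 23. The closest known reaction types are the thermal ester-to-acylketene route with capture by enol ethers, the intramolecular Friedel–Crafts acylation of 4-(2-furyl)butanoic acids at furan C3 and the SE2′ substitution of 2-(silylmethyl)furans, but an ipso C3-acylation that leaves a quaternary carbon has not been shown on this substrate class. The six-membered carbocycle closes in a 6-(enol-endo)-exo-dig mode, and attack at furan C2 instead would give a spiro five-membered ring and a cation without oxygen stabilisation. The quaternary centre is set by 1,3-chirality transfer from C4: allylic 1,3-strain with the furan 3-methyl group keeps the C4–H bond near the furan plane on the methyl side, so the ketene arm and the arylmethyl arm lie on opposite faces and the ketene is delivered to the face of its own arm, (4R) giving (3aS), and C4 then becomes sp2. The step needs facial selectivity, ring closure faster than ketene dimerisation, and an intact C4 configuration up to C–C bond formation; these rest on the strain argument, on high dilution, and on base-free neutral thermolysis of a substrate enolised towards C2 rather than C4.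

Step 13
Reactants: 23 the bicyclic trienone
Product: 24 (3aS)-5-hexanoyl-7-[(3-hexanoyl-2,4-dihydroxy-6-methoxyphenyl)methyl]-2,6-dihydroxy-3a-methyl-2,3-dihydro-1-benzofuran-4(3aH)-one (lactol epimers)
Conditions: 2 M HCl, THF/H2O 1:1, 35 °C
Reagents that add atoms: water, O
Why: Aqueous acid cleaves both MOM acetals and hydrates the enol-ether C2=C3 bond of the former furan (C-protonation, then water on the oxocarbenium ion) to the lactol, and the quaternary centre cannot be lost because the hexanoyl and arylmethyl groups keep the two ring flanks different.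

Step 14
Reactants: 24 the lactol
Product: 26 (4S)-2-hexanoyl-6-[(3-hexanoyl-2,4-dihydroxy-6-methoxyphenyl)methyl]-3,5-dihydroxy-4-methyl-4-(3-methylbut-2-en-1-yl)cyclohexa-2,5-dien-1-one (CNP0108719.1), via ring-opened aldehyde 25 (not isolated)
Conditions: i-PrPPh3I (8 equiv), KHMDS (8 equiv), THF, 0 °C; then 24 in THF/DMSO, 0 °C to rt; pH 4 buffer
Reagents that add atoms: isopropyltriphenylphosphonium iodide, CC(C)[P+](c1ccccc1)(c1ccccc1)c1ccccc1.[I-]
Why: Wittig olefination of the aldehyde form of the lactol with the non-stabilised isopropylidene ylide installs the trisubstituted alkene with no E/Z issue, the excess ylide first deprotonating the phenol and enol OH groups, whose anions are inert to it.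

**Compound list**
1 | 2,4-dihydroxy-6-methoxybenzaldehyde | COc1cc(O)cc(O)c1C=O | starting material
2 | 2-methoxy-4,6-bis(methoxymethoxy)benzaldehyde | COCOc1cc(OC)c(C=O)c(OCOC)c1 | intermediate
3 | [2-methoxy-4,6-bis(methoxymethoxy)phenyl]methanol | COCOc1cc(OC)c(CO)c(OCOC)c1 | intermediate
4 | dilithiated aryl alkoxide (not isolated) | COCOc1cc(OC)c(CO[Li])c(OCOC)c1[Li] | intermediate
5 | 1-[3-(hydroxymethyl)-4-methoxy-2,6-bis(methoxymethoxy)phenyl]hexan-1-one | CCCCCC(=O)c1c(OCOC)cc(OC)c(CO)c1OCOC | intermediate
6 | 1-[3-(bromomethyl)-4-methoxy-2,6-bis(methoxymethoxy)phenyl]hexan-1-one | CCCCCC(=O)c1c(OCOC)cc(OC)c(CBr)c1OCOC | intermediate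
7 | 3-methylfuran-2-carboxylic acid | Cc1ccoc1C(=O)O | starting material
8 | 3-methylfuran-2-carbonyl chloride (not isolated) | Cc1ccoc1C(=O)Cl | intermediate
9 | 2-diazo-1-(3-methylfuran-2-yl)ethan-1-one | Cc1ccoc1C(=O)C=[N+]=[N-] | intermediate
10 | (3-methylfuran-2-yl)ketene (not isolated) | Cc1ccoc1C=C=O | intermediate
11 | 2-(3-methylfuran-2-yl)acetic acid | Cc1ccoc1CC(=O)O | intermediate
12 | (R)-4-benzyl-1,3-oxazolidin-2-one | O=C1N[C@H](Cc2ccccc2)CO1 | starting material
13 | mixed pivalic anhydride of 11 (not isolated) | Cc1ccoc1CC(=O)OC(=O)C(C)(C)C | intermediate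
14 | (R)-4-benzyl-3-[2-(3-methylfuran-2-yl)acetyl]-1,3-oxazolidin-2-one | Cc1ccoc1CC(=O)N1[C@H](Cc2ccccc2)COC1=O | intermediate
15 | sodium (Z)-enolate of 14 (not isolated) | Cc1ccoc1/C=C(\O[Na])N1[C@H](Cc2ccccc2)COC1=O | intermediate
16 | (R)-4-benzyl-3-[(2R)-3-[3-hexanoyl-6-methoxy-2,4-bis(methoxymethoxy)phenyl]-2-(3-methylfuran-2-yl)propanoyl]-1,3-oxazolidin-2-one | Cc1ccoc1[C@@H](Cc2c(OC)cc(OCOC)c(C(=O)CCCCC)c2OCOC)C(=O)N1[C@H](Cc3ccccc3)COC1=O | intermediate
17 | (2R)-peroxy acid (not isolated) | Cc1ccoc1[C@@H](Cc2c(OC)cc(OCOC)c(C(=O)CCCCC)c2OCOC)C(=O)OO | intermediate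
18 | (2R)-3-[3-hexanoyl-6-methoxy-2,4-bis(methoxymethoxy)phenyl]-2-(3-methylfuran-2-yl)propanoic acid | Cc1ccoc1[C@@H](Cc2c(OC)cc(OCOC)c(C(=O)CCCCC)c2OCOC)C(=O)O | intermediate
19 | (2R)-acyl imidazolide of 18 (not isolated) | Cc1ccoc1[C@@H](Cc2c(OC)cc(OCOC)c(C(=O)CCCCC)c2OCOC)C(=O)n1ccnc1 | intermediate
20 | tert-butyl (4R)-5-[3-hexanoyl-6-methoxy-2,4-bis(methoxymethoxy)phenyl]-4-(3-methylfuran-2-yl)-3-oxopentanoate | Cc1ccoc1[C@@H](Cc2c(OC)cc(OCOC)c(C(=O)CCCCC)c2OCOC)C(=O)CC(=O)OC(C)(C)C | intermediate
21 | tert-butyl (4R)-2-hexanoyl-5-[3-hexanoyl-6-methoxy-2,4-bis(methoxymethoxy)phenyl]-4-(3-methylfuran-2-yl)-3-oxopentanoate (C2 enolised) | Cc1ccoc1[C@@H](Cc2c(OC)cc(OCOC)c(C(=O)CCCCC)c2OCOC)C(=O)C(C(=O)CCCCC)C(=O)OC(C)(C)C | intermediate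
22 | (R)-diacylketene (not isolated) | Cc1ccoc1[C@@H](Cc2c(OC)cc(OCOC)c(C(=O)CCCCC)c2OCOC)C(=O)C(=C=O)C(=O)CCCCC | intermediate
23 | (3aS)-5-hexanoyl-7-{[3-hexanoyl-6-methoxy-2,4-bis(methoxymethoxy)phenyl]methyl}-6-hydroxy-3a-methyl-1-benzofuran-4(3aH)-one | CCCCCC(=O)C1=C(O)C(Cc2c(OC)cc(OCOC)c(C(=O)CCCCC)c2OCOC)=C2OC=C[C@]2(C)C1=O | intermediate
24 | (3aS)-5-hexanoyl-7-[(3-hexanoyl-2,4-dihydroxy-6-methoxyphenyl)methyl]-2,6-dihydroxy-3a-methyl-2,3-dihydro-1-benzofuran-4(3aH)-one (lactol epimers) | CCCCCC(=O)C1=C(O)C(Cc2c(OC)cc(O)c(C(=O)CCCCC)c2O)=C2OC(O)C[C@]2(C)C1=O | intermediate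
25 | ring-opened aldehyde tautomer of 24 (not isolated) | CCCCCC(=O)C1=C(O)C(Cc2c(OC)cc(O)c(C(=O)CCCCC)c2O)=C(O)[C@](C)(CC=O)C1=O | intermediate
26 | (4S)-2-hexanoyl-6-[(3-hexanoyl-2,4-dihydroxy-6-methoxyphenyl)methyl]-3,5-dihydroxy-4-methyl-4-(3-methylbut-2-en-1-yl)cyclohexa-2,5-dien-1-one | CCCCCC(=O)C1=C(O)[C@@](C)(CC=C(C)C)C(O)=C(Cc2c(OC)cc(O)c(C(=O)CCCCC)c2O)C1=O | target

**Count**
Total steps: 14. Longest linear sequence: 11 (steps 1–4, then 8–14).

**Steps most likely to fail**

Step 12 (proposed new method). The C4 configuration may be lost by keto–enol tautomerism of the acylketene before ring closure, the facial discrimination may be too small, or acid-autocatalysed loss of isobutene and decarboxylation may outrun ketene formation. The fallback uses known chemistry, leaves the furan strategy, sets out from 6 and returns at 26. Commercial 2,4,6-trihydroxytoluene is C-acylated (n-C5H11COCl, AlCl3, Friedel–Crafts) to 1-(2,4,6-trihydroxy-3-methylphenyl)hexan-1-one F1. Dearomatising C-prenylation at the methyl-bearing carbon (prenyl bromide, NaOMe, MeOH, 0 °C) should give racemic 2-hexanoyl-3,5-dihydroxy-4-methyl-4-(3-methylbut-2-en-1-yl)cyclohexa-2,5-dien-1-one F2, which is resolved by preparative chromatography on a chiral stationary phase to its (S)-enantiomer F3. C-benzylation of the sodium enolate of F3 at its one free ring CH with bromide 6 should give the bis-MOM ether of the target F4, and brief mild acid (2 M HCl, MeOH, rt) removes the MOM groups to give 26.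

Step 10. The α-furyl centre may partly epimerise while the carboxyl group is activated (enolisation or ketene formation from the acyl imidazolide). The fallback sets out from 16 and returns at 20. Transamidation of the imide with Me2AlN(OMe)Me (from Me3Al and MeNHOMe·HCl, CH2Cl2, 0 °C) gives the (2R)-N-methoxy-N-methylamide F5. Addition of the lithium enolate of tert-butyl acetate (LDA, THF, −78 °C) forms a chelated tetrahedral adduct that collapses only on work-up and gives 20 without a free activated acid.

Step 14. The olefination may stall because the polyanion precipitates or the aldehyde is enolised by the excess ylide. The fallback sets out from 23 and returns at 26. Hydration of the enol ether alone (PPTS, wet acetone, 40 °C) gives the MOM-protected lactol F6. Wittig olefination of this less acidic, more soluble substrate (ylide as in step 14, about 4 equiv) gives the bis-MOM ether of the target F4, and the MOM groups are then removed with brief mild acid as above.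

**Further compounds**
F1 | step 12 | 1-(2,4,6-trihydroxy-3-methylphenyl)hexan-1-one | CCCCCC(=O)c1c(O)cc(O)c(C)c1O
F2 | step 12 | racemic 2-hexanoyl-3,5-dihydroxy-4-methyl-4-(3-methylbut-2-en-1-yl)cyclohexa-2,5-dien-1-one | CCCCCC(=O)C1=C(O)C(C)(CC=C(C)C)C(O)=CC1=O
F3 | step 12 | (4S)-2-hexanoyl-3,5-dihydroxy-4-methyl-4-(3-methylbut-2-en-1-yl)cyclohexa-2,5-dien-1-one | CCCCCC(=O)C1=C(O)[C@@](C)(CC=C(C)C)C(O)=CC1=O
F4 | step 12 | bis-MOM ether of 26 | CCCCCC(=O)C1=C(O)[C@@](C)(CC=C(C)C)C(O)=C(Cc2c(OC)cc(OCOC)c(C(=O)CCCCC)c2OCOC)C1=O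
F5 | step 10 | (2R)-3-[3-hexanoyl-6-methoxy-2,4-bis(methoxymethoxy)phenyl]-N-methoxy-N-methyl-2-(3-methylfuran-2-yl)propanamide | Cc1ccoc1[C@@H](Cc2c(OC)cc(OCOC)c(C(=O)CCCCC)c2OCOC)C(=O)N(C)OC
F6 | step 14 | MOM-protected lactol (bis-MOM ether of 24) | CCCCCC(=O)C1=C(O)C(Cc2c(OC)cc(OCOC)c(C(=O)CCCCC)c2OCOC)=C2OC(O)C[C@]2(C)C1=O
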